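I kept starting material and the forms it turns into in percent of the starting material charged, so that in Sunday's flask they drew on one budget. The flask asked about is Sunday's flask, followed further.

- Sunday's: starting material 0.50 M; coupling partner 1.1 equiv; second reagent 4 equiv; third reagent 1 equiv; protic impurity 0.15 M; the very flask that is asked about, followed so far
- flask: starting material 0.50 M; coupling partner 1.10 equiv; second reagent 4.00 equiv; third reagent 1.00 equiv; protic impurity 0.150 M; time 40 h

Sunday's run (percent of the starting material charged)

| time / h | target / % | starting material / % |
|---|---|---|
| 1.33 | 10.2 | 15.4 |
| 2.00 | 18.1 | 6.4 |
| 2.50 | 21.1 | 4.1 |
| 4.00 | 27.5 | 1.2 |
| 6.00 | 27.2 | 0.7 |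
| 8.00 | 23.6 | 0 |

(scatter of a reading: 0.5 percentage points)

- what may be going on: second reagent + intermediate A -> intermediate B; third reagent + intermediate B -> target; starting material + protic impurity -> quenched substrate; starting material + coupling partner -> intermediate A; starting material + second reagent -> side product; target -> over-reaction product

* time, not beyond 40 h, at which the flask holds most target
* the amount of target, in percent of the starting material charged, at that time
* earliest time at which at least nineteen twentieths of that best amount are there
* latest time at which they still are

Read down, Sunday's table shows starting material falling to 1.2 % at 4.00 h, while target climbs from 21.1 % at 2.50 h to 27.5 % at 4.00 h. Target in Sunday's flask therefore kept forming as fresh starting material dwindled, and the later rows, 27.2 % and 23.6 %, show it falling.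

Read across, the 4.00 h row leaves 71.3 % of the budget in neither column. I asked how much of that gap the quench could hold. Each quench turns over one protic impurity and one starting material, so I counted turnovers: at the charge, c(protic impurity) / c(starting material) comes to 30.0 %, and this share, the most the quench can take, I call the impurity allowance, a stoichiometric ceiling. The gap in Sunday's flask is larger than the allowance, so by my count at least 41 percentage points of it stood in other forms: intermediate A, intermediate B, side product or over-reaction product.

The forecast, drawn from the slopes between these readings, put the most target, 28.2 %, at 4.8 h, with the window asked about running from 3.65 h to 6.3 h, and added: “This flask is Sunday's flask, so nothing changes”.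

The flask gave 28.1 % at 4.82 h, with the window from 3.64 h to 6.29 h, within the forecast's margins.

    second reagent + intermediate A → intermediate B (k = 0.00401 /M/min)
    third reagent + intermediate B → target (k = 0.143 /M/min)
    starting material + protic impurity → quenched substrate (k = 0.0745 /M/min)
    starting material + coupling partner → intermediate A (k = 0.0328 /M/min)
    starting material + second reagent → side product (k = 0.00287 /M/min)
    target → over-reaction product (k = 0.00269 /min)

With the other concentrations held at their charge, the quench by itself gives starting material a half-life of 1.0 h, half as long as the 2.0 h of the side path, yet at 40.0 h the flask holds 23.5 % of quenched substrate beside 22.5 % of side product. That quenched substrate stands below the allowance of 30.0 %, with 22 % of the protic impurity still unbound. A changed recipe shows what would make the forecast wrong: the neighbour charged with 0.280 equiv of coupling partner has a best of 10.7 %, less than forecast, and under the same allowance it ends with 29.1 % of quenched substrate and 3.14 % of its charged protic impurity left.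

The data were computed for an exercise; the scatter is artificial.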